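All runs stem from a simulated flask with constants of no real substance; noise was put on by code.

Start from the target: it comes out of the substrate, so first ask how much substrate each flask has used by the end of 4.0 h.

all flasks: substrate 0.20 M
- autumn: reagent 0.22 M; initiator 4.6 mM; run made earlier
- spring: reagent 0.22 M; initiator 31 mM; run made earlier
- dusk: reagent 0.22 M; initiator 180 mM; run made earlier
- Monday's: reagent 0.220 M; initiator 6.0 mM; time 4.0 h
- Wednesday's: reagent 0.220 M; initiator 20 mM; time 4.0 h
- Tuesday's: reagent 0.220 M; initiator 60 mM; time 4.0 h
- Sunday's: reagent 0.220 M; initiator 200 mM; time 4.0 h

| run | time / min | target / % | substrate / % |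
|---|---|---|---|
| autumn | 25.0 | 2 | 95 |
| autumn | 50.0 | 4 | 97 |
| autumn | 80.0 | 7 | 91 |
| autumn | 90.0 | 8 | 91 |
| autumn | 120 | 7 | 89 |
| spring | 25.0 | 9 | 91 |
| spring | 50.0 | 10 | 85 |
| spring | 80.0 | 17 | 76 |
| spring | 90.0 | 15 | 73 |
| spring | 120 | 17 | 68 |
| dusk | 25.0 | 11 | 75 |
| dusk | 50.0 | 22 | 55 |
| dusk | 80.0 | 30 | 30 |
| dusk | 90.0 | 30 | 28 |
| dusk | 120 | 34 | 7 |

(each reading ± 1.5 percentage points)

- the analysis behind the earlier runs scatters by 1.5 percentage points, standard deviation
- "hardly changes" means that all values lie within two and a half points (for a concentration: within two and a half percent of the largest)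

* amount of target at the end, in percent of the substrate charged for Monday's, Wednesday's, Tuesday's, Sunday's, in this order
* the shape of the row from first to last (falls, then rises / rises, then falls / hardly changes / falls all the way / rises all the way)

Take the spring run at its last reading: 32.0% of the substrate is used in 120 min. At that pace the charge would last 6.25 h. Call this the clearing time: the time a flask needs to use its charge of substrate at its average pace. Suppose a chain, half order in initiator, so that the clearing time goes as one over the square root of [initiator].

Test it. For the autumn run the rule leaves 87.7% at 120 min, and you read 89%. But for the dusk run it leaves 48.6% at 80.0 min, and you read 30%, so that run is faster than the rule. I therefore trust the rule only between autumn and spring, where Monday's and Wednesday's lie.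

A second doubt: the pace slackens, since the spring reading at 80.0 min gives a clearing time of 5.56 h. I keep the later, longer value. The rule then leaves 71.8% in Monday's and 48.6% in Wednesday's.

Now the target. Spring's selectivity, target per substrate used, reads 53.1%, which would give 15.0% for Monday's and 27.3% for Wednesday's. The objection is that spring's target stands still over its last readings while substrate falls from 76% to 68%, so these are upper marks. For lower marks I take the last target readings of the runs that by then had used less substrate than I reckon for each flask: 7% from autumn for Monday's and 17% from spring for Wednesday's. My answer lies between the marks.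

Sunday's clearing time by the rule is 2.46 h, shorter than the run, so I expect its row to turn down.

The forecast, judging that “the target is probably lost first-order”, gives 9%, 14%, 20% and 9%, with the shape "rises, then falls". Its Wednesday value is below my lower mark.

The flasks give 12.2%, 19.9%, 28.6% and 22.0%: the shape is "rises, then falls", as forecast, but each value stands above the forecast.

    2 first chain carrier → ended chains A (k = 8.00 × 10⁸ L mol⁻¹ s⁻¹)
    reagent + first chain carrier ⇌ target + second chain carrier (K = 5.61, k = 70600 L mol⁻¹ min⁻¹)
    substrate + initiating radical → capped initiator + first chain carrier (k = 27400 L mol⁻¹ s⁻¹)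
    substrate + second chain carrier → by-product + first chain carrier (k = 1.96 × 10⁵ L mol⁻¹ min⁻¹)
    2 second chain carrier → ended chains B (k = 2.00 × 10⁷ L mol⁻¹ s⁻¹)
    initiator → 2 initiating radical (k = 0.00203 min⁻¹)
    target ⇌ isomer of the product (K = 2.44, k = 0.00743 min⁻¹)

The clearing time of 6.25 h gave 71.8% of substrate left in Monday's, where the flask holds 74%, and 48.6% in Wednesday's, where it holds 54%. In Monday's, target and isomer of the product relax towards each other with a half-life of 1.10 h, short against the run of 4.0 h, and at the end that flask holds 11.0% of the isomer of the product beside 12.2% of target.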